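**Strategy**

The dihydropyranone ring (ring B: O1, C2, C3, C4) is disconnected at O1–C2 and C3–C4 to an ortho-hydroxy aldehyde on ring A and but-2-yne. In one pot, chelation-assisted rhodium hydroacylation joins the formyl carbon (C4) to the alkyne, and quinidine then closes the C8a phenol onto the resulting tigloyl ketone with kinetic protonation, setting cis-(2S,3R). The step exploits the ortho pair C4a–CHO/C8a–OH; the C5 oxygen is tied to the side-chain carboxyl as a six-membered lactone, so only one phenol can close. This precursor comes from phloroglucinol by Pechmann condensation and asymmetric CuH reduction, which sets the side-chain centre.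

Key step: step 7

Remarks on the chemistry:
- Target atoms carry chromanone numbering (O1, C2, C3, C4, C4a, C5 to C8, C8a); ring A is the benzene ring and ring B the pyranone ring.
- Assumption: the senses of induction of (S)-DTBM-SEGPHOS/CuH (4R) and of quinidine (2S) are assigned by analogy with 4-substituted coumarins and o-tigloylphenols. The antipodal ligand, or quinine, would be used if either sense proved opposite.

**Route**

Step 1
Reactants: 1 phloroglucinol; 2 ethyl 3-oxooctanoate
Product: 3 5,7-dihydroxy-4-pentyl-2H-chromen-2-one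
Conditions: CF3SO3H, 0 °C to rt; ice-water
Reagents that add atoms: none
Why: Pechmann condensation (transesterification at a phenol oxygen, then intramolecular hydroxyalkylation at the ketone and dehydration); the threefold symmetry of 1 allows only one coumarin.

Step 2
Reactants: 3 5,7-dihydroxy-4-pentyl-2H-chromen-2-one
Product: 5 (4R)-5,7-dihydroxy-4-pentylchroman-2-one, via tris-silyl ketene acetal 4 (not isolated)
Conditions: Cu(OAc)2·H2O (5 mol %), (S)-DTBM-SEGPHOS (5.5 mol %), (EtO)2MeSiH (5 equiv), THF/toluene, rt; then 1 M HCl, THF, 0 °C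
Reagents that add atoms: none
Why: Ligand-controlled copper hydride 1,4-reduction of a β,β-disubstituted unsaturated lactone: the phenols are silylated in situ with loss of H2, hydride is delivered to one face of C4 (new 4R centre, catalyst control), and the enolate is held as silyl ketene acetal 4, which should shield the aryl lactone from over-reduction until the acidic work-up.

Step 3
Reactants: 5 (4R)-5,7-dihydroxy-4-pentylchroman-2-one
Product: 6 (4R)-5,7-dihydroxy-2-oxo-4-pentylchromane-8-carbaldehyde
Conditions: POCl3, DMF, MeCN, 0 °C to rt; then H2O, 40 °C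
Reagents that add atoms: N,N-dimethylformamide CN(C)C=O; water O
Why: Vilsmeier–Haack formylation, expected at C8 (para to the C5 hydroxyl, flanked by the tied-back lactone oxygen) rather than at C6 (between two hydroxyls, one buttressed by the C4 pentyl group), as in the related 5,7-dihydroxy-4-alkylcoumarins.

Step 4
Reactants: 6 (4R)-5,7-dihydroxy-2-oxo-4-pentylchromane-8-carbaldehyde
Product: 7 (4R)-7-hydroxy-5-methoxy-2-oxo-4-pentylchromane-8-carbaldehyde
Conditions: MeI (1.1 equiv), K2CO3 (1.1 equiv), acetone, rt
Reagents that add atoms: iodomethane CI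
Why: Williamson methylation; the C7 hydroxyl is hydrogen-bonded to the formyl group, whereas the C5 hydroxyl para to it is free and more acidic, so one equivalent should methylate O5 only.

Step 5
Reactants: 7 (4R)-7-hydroxy-5-methoxy-2-oxo-4-pentylchromane-8-carbaldehyde
Product: 8 (4R)-7-hydroxy-6-iodo-5-methoxy-2-oxo-4-pentylchromane-8-carbaldehyde
Conditions: NIS, TFA (cat.), MeCN, 0 °C to rt
Reagents that add atoms: N-iodosuccinimide O=C1CCC(=O)N1I
Why: Electrophilic aromatic iodination at C6, the only unsubstituted ring position, activated by the ortho hydroxyl and methoxyl groups.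

Step 6
Reactants: 8 (4R)-7-hydroxy-6-iodo-5-methoxy-2-oxo-4-pentylchromane-8-carbaldehyde; 9 tributyl(3-methylbut-2-en-1-yl)stannane
Product: 10 (4R)-7-hydroxy-5-methoxy-6-(3-methylbut-2-en-1-yl)-2-oxo-4-pentylchromane-8-carbaldehyde
Conditions: Pd(PPh3)4 (5 mol %), CuI (10 mol %), DMF, 80 °C
Reagents that add atoms: none
Why: Stille coupling at the C–I bond with transfer of the prenyl group through its tin-bearing carbon, which should give the linear 3-methylbut-2-enyl arene; lactone, aldehyde and free phenol tolerate the neutral conditions.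

Step 7
Reactants: 10 (4R)-7-hydroxy-5-methoxy-6-(3-methylbut-2-en-1-yl)-2-oxo-4-pentylchromane-8-carbaldehyde; 11 but-2-yne
Product: 13 (4R,8S,9R)-5-methoxy-8,9-dimethyl-6-(3-methylbut-2-en-1-yl)-4-pentyl-3,4,8,9-tetrahydro-2H,10H-pyrano[2,3-f]chromene-2,10-dione (the lactone of 14), via tigloyl phenol 12 (not isolated)
Conditions: [Rh(cod)OMe]2 (2.5 mol %), dppf (5.5 mol %), but-2-yne (3 equiv), PhCl, 60 °C, sealed tube; then vent excess alkyne, quinidine (20 mol %), PhCl, 10 °C
Reagents that add atoms: none
Why: The phenoxide-bound monovalent rhodium inserts into the formyl C–H bond to give a five-membered acyl rhodium hydride chelate; syn hydrometalation of but-2-yne and C–C reductive elimination form C3–C4 and give the (E)-enone 12. Quinidine then deprotonates the only free phenol (its C9 hydroxyl hydrogen-bonding the ketone), and the ion-paired phenoxide adds to the β-carbon to form O1–C2, closing ring B in a 6-endo-trig oxa-Michael mode. The closest known reaction types are the tandem alkyne hydroacylation/oxo-Michael addition of salicylaldehydes and the cinchona-alkaloid-catalysed intramolecular oxa-Michael addition of o-tigloylphenols to cis-2,3-dimethylchroman-4-ones. C2 (2S; C8 of 13) is set by the alkaloid, quinidine being the pseudoenantiomer of the quinine that favours the 2R series; C3 (3R; C9 of 13) is set by kinetic protonation of the ring enol on the face anti to the C2 methyl group, which gives the cis pair. The step needs chemoselectivity for the alkyne over the trisubstituted prenyl alkene, closure by a single phenol (secured by the lactone that masks the C5 oxygen), and no later epimerisation to the trans isomer (weak base, low temperature, stopping at full conversion). The remote 4R centre should exert no significant influence.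

Step 8
Reactants: 13 (4R,8S,9R)-5-methoxy-8,9-dimethyl-6-(3-methylbut-2-en-1-yl)-4-pentyl-3,4,8,9-tetrahydro-2H,10H-pyrano[2,3-f]chromene-2,10-dione
Product: 14 (3R)-3-[(2S,3R)-5-hydroxy-7-methoxy-2,3-dimethyl-8-(3-methylbut-2-en-1-yl)-4-oxochroman-6-yl]octanoic acid (CNP0217102.1)
Conditions: LiOH (3 equiv), THF/H2O, 0 °C, short reaction time; then cold 1 M HCl to pH 3
Reagents that add atoms: lithium hydroxide [Li+].[OH-]
Why: Saponification of the aryl lactone should be much faster than enolisation at C3, and the liberated C5 phenoxide, conjugated to the C4 ketone, disfavours enolate formation, so the cis-2,3 pair should survive brief exposure at 0 °C before acidification.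

**Compound list**

1 | phloroglucinol | Oc1cc(O)cc(O)c1 | starting material
2 | ethyl 3-oxooctanoate | CCCCCC(=O)CC(=O)OCC | starting material
3 | 5,7-dihydroxy-4-pentyl-2H-chromen-2-one | CCCCCC1=CC(=O)Oc2cc(O)cc(O)c12 | intermediate
4 | (4R)-2,5,7-tris[diethoxy(methyl)silyloxy]-4-pentyl-4H-chromene (not isolated) | CCCCC[C@@H]1C=C(O[Si](C)(OCC)OCC)Oc2cc(O[Si](C)(OCC)OCC)cc(O[Si](C)(OCC)OCC)c12 | intermediate
5 | (4R)-5,7-dihydroxy-4-pentylchroman-2-one | CCCCC[C@@H]1CC(=O)Oc2cc(O)cc(O)c12 | intermediate
6 | (4R)-5,7-dihydroxy-2-oxo-4-pentylchromane-8-carbaldehyde | CCCCC[C@@H]1CC(=O)Oc2c(C=O)c(O)cc(O)c12 | intermediate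
7 | (4R)-7-hydroxy-5-methoxy-2-oxo-4-pentylchromane-8-carbaldehyde | CCCCC[C@@H]1CC(=O)Oc2c(C=O)c(O)cc(OC)c12 | intermediate
8 | (4R)-7-hydroxy-6-iodo-5-methoxy-2-oxo-4-pentylchromane-8-carbaldehyde | CCCCC[C@@H]1CC(=O)Oc2c(C=O)c(O)c(I)c(OC)c12 | intermediate
9 | tributyl(3-methylbut-2-en-1-yl)stannane | CCCC[Sn](CCCC)(CCCC)CC=C(C)C | starting material
10 | (4R)-7-hydroxy-5-methoxy-6-(3-methylbut-2-en-1-yl)-2-oxo-4-pentylchromane-8-carbaldehyde | CCCCC[C@@H]1CC(=O)Oc2c(C=O)c(O)c(CC=C(C)C)c(OC)c12 | intermediate
11 | but-2-yne | CC#CC | starting material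
12 | (4R)-7-hydroxy-5-methoxy-8-[(E)-2-methylbut-2-enoyl]-6-(3-methylbut-2-en-1-yl)-4-pentylchroman-2-one (not isolated) | CCCCC[C@@H]1CC(=O)Oc2c(C(=O)/C(C)=C/C)c(O)c(CC=C(C)C)c(OC)c12 | intermediate
13 | (4R,8S,9R)-5-methoxy-8,9-dimethyl-6-(3-methylbut-2-en-1-yl)-4-pentyl-3,4,8,9-tetrahydro-2H,10H-pyrano[2,3-f]chromene-2,10-dione | CCCCC[C@@H]1CC(=O)Oc2c3c(c(CC=C(C)C)c(OC)c12)O[C@@H](C)[C@@H](C)C3=O | intermediate
14 | (3R)-3-[(2S,3R)-5-hydroxy-7-methoxy-2,3-dimethyl-8-(3-methylbut-2-en-1-yl)-4-oxochroman-6-yl]octanoic acid | CCCCC[C@H](CC(=O)O)c1c(O)c2c(c(CC=C(C)C)c1OC)O[C@@H](C)[C@@H](C)C2=O | target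

**Step count and risks**

Total step count: 8. Longest linear sequence: 8 steps (from 1 and 2).

Steps most likely to fail:

Step 7. The hindered aldehyde, flanked by two oxygen substituents, may decarbonylate or react sluggishly in the hydroacylation. Residual rhodium phenoxide may also promote an unselective or trans-selective background cyclisation that erodes diastereomeric purity. Fallback: setting out from 10, a Nozaki–Hiyama–Kishi coupling with (E)-2-bromobut-2-ene (CrCl2, NiCl2 cat., DMF, rt) would give (4R)-7-hydroxy-8-[(E)-1-hydroxy-2-methylbut-2-enyl]-5-methoxy-6-(3-methylbut-2-en-1-yl)-4-pentylchroman-2-one F1 as a mixture of carbinol epimers. MnO2 in CH2Cl2 would oxidise it to the enone, which rejoins the route at 12, now isolated and purified. A separate quinidine-catalysed oxa-Michael closure (PhCl, 10 °C) then leads to 13.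

Step 2. Hydride delivery to the β-carbon, hindered by the peri C5 oxygen of an electron-rich coumarin, may be slow or poorly face-selective, and the aryl lactone may be over-reduced to the lactol. Fallback: setting out from 3, hydrogenation (H2, Pd/C, AcOH, 50 °C) would give racemic 5,7-dihydroxy-4-pentylchroman-2-one F2. Preparative chromatography on a chiral stationary phase (amylose tris(3,5-dimethylphenylcarbamate), CO2/MeOH) would separate the enantiomers, and the (4R)-enantiomer rejoins the route at 5.

Step 8. Hydroxide may enolise C3 before or during lactone opening, causing cis-to-trans epimerisation or retro-oxa-Michael ring opening with loss of the C2 configuration. Fallback: setting out from 13, acid-catalysed alcoholysis (PPTS cat., allyl alcohol, rt) would open the lactone to prop-2-enyl (3R)-3-[(2S,3R)-5-hydroxy-7-methoxy-2,3-dimethyl-8-(3-methylbut-2-en-1-yl)-4-oxochroman-6-yl]octanoate F3. Neutral deallylation with Pd(PPh3)4 (cat.) and PhSiH3 in CH2Cl2 at rt would then give the acid, arriving at 14.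

**Further compounds**

F1 | step 7 | (4R)-7-hydroxy-8-[(E)-1-hydroxy-2-methylbut-2-enyl]-5-methoxy-6-(3-methylbut-2-en-1-yl)-4-pentylchroman-2-one (carbinol epimers) | CCCCC[C@@H]1CC(=O)Oc2c(C(O)/C(C)=C/C)c(O)c(CC=C(C)C)c(OC)c12
F2 | step 2 | racemic 5,7-dihydroxy-4-pentylchroman-2-one | CCCCCC1CC(=O)Oc2cc(O)cc(O)c12
F3 | step 8 | prop-2-enyl (3R)-3-[(2S,3R)-5-hydroxy-7-methoxy-2,3-dimethyl-8-(3-methylbut-2-en-1-yl)-4-oxochroman-6-yl]octanoate | CCCCC[C@H](CC(=O)OCC=C)c1c(O)c2c(c(CC=C(C)C)c1OC)O[C@@H](C)[C@@H](C)C2=O
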